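**Retrosynthetic overview** (chromanone numbering; side chain C1′ on C2 to C15′)
1. Target 14 ⇐ dienyl chromanone 13 by one global hydrogenation (two C=C, two benzyl ethers); 13 ⇐ chromanol 12 by oxidation at C4.
2. Key disconnection of 12: the side-chain bond C3′–C4′ and the ring bond O1–C2 are cut together, giving the acyclic dienyl phenol 8 and (E)-1-iodododec-1-ene 11. Forward, one Pd-catalysed asymmetric Heck/Tsuji–Trost cascade makes both bonds, the pyran ring (the only ring formed in the route; the benzene ring is bought) and the C2 stereocentre.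
3. Enabling feature: O1–C2 and C3′–C4′ are 1,4-related across C2–C1′–C2′–C3′. At the diene level (C2=C1′–C2′=C3′) this unit takes carbon at C3′ and oxygen at C2, and the phenol oxygen on C8a is tied to C2 through C4a–C4–C3, so only the six-membered pyran ring can close.
4. 8 ⇐ salicylaldehyde 6 + pentadienylsilane 7 (C3–C4 bond); 6 ⇐ 2,5-dihydroxybenzaldehyde 1 by benzylation, Baeyer–Villiger/Dakin oxidation and ortho-formylation; 11 ⇐ dodec-1-yne 9.

Key step: step 6

Remark: (2E)-penta-2,4-dien-1-yl(trimethyl)silane 7 is taken as a catalogue reagent; if it must be made, pentadienyllithium (penta-1,4-diene, n-BuLi) is silylated with Me3SiCl.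
Remark: which antipode of the chiral ligand delivers (2S)-12 cannot be assigned in advance; it is to be fixed in a pilot run and the other antipode used if needed.

**Step 1**
Reactants: 1 2,5-dihydroxybenzaldehyde
Product: 2 2,5-bis(benzyloxy)benzaldehyde
Conditions: BnBr (2.4 equiv), K2CO3, DMF, 60 °C
Reagents that add atoms: benzyl bromide, BrCc1ccccc1
Why: Williamson ether synthesis; carbonate in DMF should alkylate both phenols, the hydrogen-bonded 2-OH on warming.

**Step 2**
Reactants: 2 2,5-bis(benzyloxy)benzaldehyde
Product: 4 2,5-bis(benzyloxy)phenol, via aryl formate 3 (not isolated)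
Conditions: mCPBA, CH2Cl2, 0 °C to rt; NaHCO3 wash; then K2CO3 (cat.), MeOH, rt
Reagents that add atoms: mCPBA (3-chloroperoxybenzoic acid), OOC(=O)c1cccc(Cl)c1
Why: Baeyer–Villiger oxidation of an electron-rich benzaldehyde (Dakin-type) should proceed by aryl migration to the aryl formate, which is methanolysed to the phenol.

**Step 3**
Reactants: 4 2,5-bis(benzyloxy)phenol
Product: 6 3,6-bis(benzyloxy)-2-hydroxybenzaldehyde, via salicyl alcohol 5 (not isolated)
Conditions: (CH2O)n, MgCl2, Et3N, MeCN, reflux; aq. HCl work-up
Reagents that add atoms: paraformaldehyde (as formaldehyde), C=O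
Why: Magnesium-mediated ortho-specific formylation (Casnati–Skattebøl): the magnesium phenoxide should direct formaldehyde to the only free ortho position, and a second formaldehyde oxidises the benzylic alkoxide by hydride transfer.

**Step 4**
Reactants: 6 3,6-bis(benzyloxy)-2-hydroxybenzaldehyde; 7 (2E)-penta-2,4-dien-1-yl(trimethyl)silane
Product: 8 (3E)-1-[3,6-bis(benzyloxy)-2-hydroxyphenyl]hexa-3,5-dien-1-ol (racemic at C1)
Conditions: TiCl4, CH2Cl2, –78 °C; aq. NaHCO3
Reagents that add atoms: none
Why: Hosomi–Sakurai pentadienylation: the Ti-chelated aldehyde should be attacked by the ε-terminus of the dienylsilane (SE2″) with loss of silicon, giving the conjugated (E)-diene; the new carbinol centre forms as a racemate and is removed by oxidation in step 7.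

**Step 5**
Reactants: 9 dodec-1-yne
Product: 11 (E)-1-iodododec-1-ene, via alkenylzirconocene chloride 10 (not isolated)
Conditions: Cp2Zr(H)Cl, THF, rt; then I2, 0 °C
Reagents that add atoms: iodine, II
Why: Hydrozirconation–iodination: syn addition of Zr–H places Zr on the terminal carbon and iodinolysis of the C–Zr bond proceeds with retention, which should give the (E)-alkenyl iodide.

**Step 6**
Reactants: 8 (3E)-1-[3,6-bis(benzyloxy)-2-hydroxyphenyl]hexa-3,5-dien-1-ol; 11 (E)-1-iodododec-1-ene
Product: 12 (2S)-5,8-bis(benzyloxy)-2-[(1E,4E)-pentadeca-1,4-dien-1-yl]-3,4-dihydro-2H-chromen-4-ol (both C4 epimers)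
Conditions: Pd2(dba)3 (2.5 mol %), chiral sulfinamide–phosphine ligand L* (Sadphos type, 10 mol %), K3PO4, degassed toluene, 60 °C
Reagents that add atoms: none
Why: Proposed new method: oxidative addition of Pd(0) to 11 gives an alkenyl–Pd(II) iodide that inserts the terminal C=C of the diene of 8 with the alkenyl group going to the CH2 terminus (this makes the C3′–C4′ bond), and the resulting syn-η3-allyl–Pd(II) over C2′–C1′–C2 is opened at C2 by the tethered phenoxide (this makes O1–C2) with return of Pd(0). The closest known reaction type is the Pd-catalysed Heck/Tsuji–Trost 1,2-/1,4-difunctionalisation of 1,3-dienes with aryl or alkenyl halides and O-, N- or C-nucleophiles (Larock heteroannulation and its enantioselective three-component and nucleophile-tethered variants); new here is a phenol tethered to an acyclic diene, closed by an external alkenyl iodide. The pyran ring closes by 6-exo attack of the phenoxide oxygen on the allyl terminus C2, the other terminus C2′ requiring an eight-membered ring. The C2 stereocentre is controlled by the chiral ligand, which selects the diene face in the migratory insertion, the C–O bond then forming anti to Pd with stereospecificity; the racemic C4 carbinol only leads to C4 epimers that converge in step 7. The step needs insertion at C3′ rather than at the internal alkene, attack by the phenol rather than by the C4 hydroxyl, and no β-hydride loss to a triene: the unsubstituted diene terminus, the pKa gap between phenol and alcohol under K3PO4 (the alkoxide could only close a four-membered or a strained unsaturated six-membered ring), and fast intramolecular capture should secure these. Running the cascade at the carbinol level rather than the ketone level avoids base-mediated conjugation of a β,γ-unsaturated ketone and keeps the product aryl ether a poor leaving group toward re-ionisation by Pd(0).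

**Step 7**
Reactants: 12 (2S)-5,8-bis(benzyloxy)-2-[(1E,4E)-pentadeca-1,4-dien-1-yl]-3,4-dihydro-2H-chromen-4-ol
Product: 13 (2S)-5,8-bis(benzyloxy)-2-[(1E,4E)-pentadeca-1,4-dien-1-yl]-2,3-dihydro-4H-chromen-4-one
Conditions: DMP, CH2Cl2, 0 °C to rt
Reagents that add atoms: none
Why: Dess–Martin oxidation of the secondary benzylic alcohol should take both C4 epimers to one ketone; the non-basic medium leaves the β-aryloxy ketone stereocentre C2 untouched.

**Step 8**
Reactants: 13 (2S)-5,8-bis(benzyloxy)-2-[(1E,4E)-pentadeca-1,4-dien-1-yl]-2,3-dihydro-4H-chromen-4-one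
Product: 14 (2R)-5,8-dihydroxy-2-pentadecyl-2,3-dihydro-4H-chromen-4-one (target)
Conditions: H2 (1 atm), 10% Pd/C, EtOAc, rt, then work-up under argon
Reagents that add atoms: none
Why: Heterogeneous catalytic hydrogenation should saturate both disubstituted C=C bonds and hydrogenolyse both benzyl ethers in one neutral operation without touching C2; the descriptor changes from S to R only because the saturated side chain now ranks below C3 in the CIP order.

**Compound list**
1 | 2,5-dihydroxybenzaldehyde | O=Cc1cc(O)ccc1O | starting material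
2 | 2,5-bis(benzyloxy)benzaldehyde | O=Cc1cc(OCc2ccccc2)ccc1OCc1ccccc1 | intermediate
3 | 2,5-bis(benzyloxy)phenyl formate | O=COc1cc(OCc2ccccc2)ccc1OCc1ccccc1 | intermediate
4 | 2,5-bis(benzyloxy)phenol | Oc1cc(OCc2ccccc2)ccc1OCc1ccccc1 | intermediate
5 | 3,6-bis(benzyloxy)-2-(hydroxymethyl)phenol (formed as its magnesium salt) | OCc1c(O)c(OCc2ccccc2)ccc1OCc1ccccc1 | intermediate
6 | 3,6-bis(benzyloxy)-2-hydroxybenzaldehyde | O=Cc1c(O)c(OCc2ccccc2)ccc1OCc1ccccc1 | intermediate
7 | (2E)-penta-2,4-dien-1-yl(trimethyl)silane | C=C/C=C/C[Si](C)(C)C | starting material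
8 | (3E)-1-[3,6-bis(benzyloxy)-2-hydroxyphenyl]hexa-3,5-dien-1-ol (racemic) | C=C/C=C/CC(O)c1c(O)c(OCc2ccccc2)ccc1OCc1ccccc1 | intermediate
9 | dodec-1-yne | CCCCCCCCCCC#C | starting material
10 | chloridobis(cyclopentadienyl)[(1E)-dodec-1-en-1-yl]zirconium | CCCCCCCCCC/C=C/[Zr](Cl)(C1C=CC=C1)C1C=CC=C1 | intermediate
11 | (E)-1-iodododec-1-ene | CCCCCCCCCC/C=C/I | intermediate
12 | (2S)-5,8-bis(benzyloxy)-2-[(1E,4E)-pentadeca-1,4-dien-1-yl]-3,4-dihydro-2H-chromen-4-ol (both C4 epimers) | CCCCCCCCCC/C=C/C/C=C/[C@@H]1CC(O)c2c(OCc3ccccc3)ccc(OCc3ccccc3)c2O1 | intermediate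
13 | (2S)-5,8-bis(benzyloxy)-2-[(1E,4E)-pentadeca-1,4-dien-1-yl]-2,3-dihydro-4H-chromen-4-one | CCCCCCCCCC/C=C/C/C=C/[C@@H]1CC(=O)c2c(OCc3ccccc3)ccc(OCc3ccccc3)c2O1 | intermediate
14 | (2R)-5,8-dihydroxy-2-pentadecyl-2,3-dihydro-4H-chromen-4-one | CCCCCCCCCCCCCCC[C@@H]1CC(=O)c2c(O)ccc(O)c2O1 | target

**Step count**
Total steps: 8. Longest linear sequence: 7 (steps 1–4, 6–8); step 5 is a one-step side branch.

**Steps most likely to fail**

Step 6 (proposed new method). The allyl–palladium stage may be lost by β-hydride elimination to a triene before the C–O bond closes, or the ligand may discriminate the diene faces poorly in the presence of the C4 carbinol centre. The fallback uses known chemistry only, sets out from phenol 4 (with iodide 11) and comes back to the route at 14. Mitsunobu etherification of 4 with the known methyl (3S)-3-hydroxyhex-5-enoate (PPh3, DIAD, inversion) should give methyl (3R)-3-[2,5-bis(benzyloxy)phenoxy]hex-5-enoate F1. Saponification (LiOH) gives (3R)-3-[2,5-bis(benzyloxy)phenoxy]hex-5-enoic acid F2. Intramolecular Friedel–Crafts acylation (TFAA, CH2Cl2, 0 °C) at the only free ortho position gives (2R)-2-allyl-5,8-bis(benzyloxy)chroman-4-one F3. Hydroboration of the allyl group with 9-BBN gives (2R)-5,8-bis(benzyloxy)-2-[3-(9-borabicyclo[3.3.1]nonan-9-yl)propyl]chroman-4-one F4, which is not isolated. B-alkyl Suzuki–Miyaura coupling of F4 with 11 (PdCl2(dppf), K3PO4) gives (2R)-5,8-bis(benzyloxy)-2-[(4E)-pentadec-4-en-1-yl]chroman-4-one F5. Hydrogenation under the conditions of step 8 then gives 14; the alkene of F5 is remote from the ring oxygen.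

Step 8. Hydrogenolysis of the allylic C2–O bond (opening of the pyranone ring) may compete with saturation of the C1′=C2′ bond before the alkene is gone. The fallback sets out from 13 and comes back at 14. Diimide reduction (2-nitrobenzenesulfonyl hydrazide, Et3N, CH2Cl2, rt) saturates both C=C bonds without any C–O cleavage and should give (2R)-5,8-bis(benzyloxy)-2-pentadecylchroman-4-one F6. The benzyl ethers of F6, which no longer carries an allylic ether, are then removed by H2, Pd/C to give 14.

Step 4. The titanium benzylic alkoxide, flanked by two ring oxygens, may ionise to an ortho-quinone methide and take up a second silane. The silane may also attack through its internal carbon, or be protodesilylated by HCl released from TiCl4 and the phenol. The fallback avoids Lewis acid, sets out from 6 and comes back at 8. Addition of allylmagnesium bromide (2.2 equiv, THF, –78 °C) should give 1-[3,6-bis(benzyloxy)-2-hydroxyphenyl]but-3-en-1-ol F7. Cross-metathesis with acrolein (second-generation Ru catalyst) gives (2E)-5-[3,6-bis(benzyloxy)-2-hydroxyphenyl]-5-hydroxypent-2-enal F8, which is used at once. Wittig methylenation (Ph3P=CH2, excess, –78 °C) then gives 8.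

**Further compounds**
F1 | step 6 | methyl (3R)-3-[2,5-bis(benzyloxy)phenoxy]hex-5-enoate | C=CC[C@H](CC(=O)OC)Oc1cc(OCc2ccccc2)ccc1OCc1ccccc1
F2 | step 6 | (3R)-3-[2,5-bis(benzyloxy)phenoxy]hex-5-enoic acid | C=CC[C@H](CC(=O)O)Oc1cc(OCc2ccccc2)ccc1OCc1ccccc1
F3 | step 6 | (2R)-2-allyl-5,8-bis(benzyloxy)-2,3-dihydro-4H-chromen-4-one | C=CC[C@@H]1CC(=O)c2c(OCc3ccccc3)ccc(OCc3ccccc3)c2O1
F4 | step 6 | (2R)-5,8-bis(benzyloxy)-2-[3-(9-borabicyclo[3.3.1]nonan-9-yl)propyl]-2,3-dihydro-4H-chromen-4-one | C1CCC2CCCC1B2CCC[C@@H]1CC(=O)c2c(OCc3ccccc3)ccc(OCc3ccccc3)c2O1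
F5 | step 6 | (2R)-5,8-bis(benzyloxy)-2-[(4E)-pentadec-4-en-1-yl]-2,3-dihydro-4H-chromen-4-one | CCCCCCCCCC/C=C/CCC[C@@H]1CC(=O)c2c(OCc3ccccc3)ccc(OCc3ccccc3)c2O1
F6 | step 8 | (2R)-5,8-bis(benzyloxy)-2-pentadecyl-2,3-dihydro-4H-chromen-4-one | CCCCCCCCCCCCCCC[C@@H]1CC(=O)c2c(OCc3ccccc3)ccc(OCc3ccccc3)c2O1
F7 | step 4 | 1-[3,6-bis(benzyloxy)-2-hydroxyphenyl]but-3-en-1-ol (racemic) | C=CCC(O)c1c(O)c(OCc2ccccc2)ccc1OCc1ccccc1
F8 | step 4 | (2E)-5-[3,6-bis(benzyloxy)-2-hydroxyphenyl]-5-hydroxypent-2-enal (racemic) | O=C/C=C/CC(O)c1c(O)c(OCc2ccccc2)ccc1OCc1ccccc1
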